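(The data are calculated from invented constants.)

Two questions open this examination of the flasks: what do the earlier runs show, and what does that allow at the hot end?

all flasks: reagent in the second phase 0.118 M
- south: substrate 0.029 M; temperature 25 °C; run made earlier
- west: substrate 0.044 M; temperature 70 °C; run made earlier
- winter: substrate 0.059 M; temperature 50 °C; time 2.0 d; volume of the second phase over the first 2.0
- noon: substrate 0.059 M; temperature 30 °C; time 2.0 d; volume of the second phase over the first 2.0
- summer: substrate 0.059 M; temperature 110 °C; time 2.0 d; volume of the second phase over the first 2.0
- spring: substrate 0.059 M; temperature 40 °C; time 2.0 d; volume of the second phase over the first 2.0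
- dusk: substrate 0.059 M; temperature 70 °C; time 2.0 d; volume of the second phase over the first 2.0
- midnight: substrate 0.059 M; temperature 90 °C; time 2.0 d; volume of the second phase over the first 2.0

south run (percent of the substrate charged)

| time / d | target / % | substrate / % |
|---|---|---|
| 4.00 | 5.4 | 95.7 |
| 8.00 | 9.9 | 89.7 |
| 12.0 | 15.4 | 85.2 |
| 15.0 | 18.4 | 81.4 |
| 20.0 | 24.8 | 75.9 |

west run (percent of the substrate charged)

| time / h | target / % | substrate / % |
|---|---|---|
| 4.00 | 1.2 | 98.5 |
| 8.00 | 4.6 | 95.4 |
| 15.0 | 10.5 | 90.1 |
| 25.0 | 20.8 | 79.8 |
| 50.0 | 41.7 | 57.5 |

(standard deviation of a reading: 0.5 percentage points)

1. the flasks put in order of amount of target, in percent of the substrate charged, best first, at 2.0 d (winter / noon / summer / spring / dusk / midnight)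
2. the amount of target, in percent of the substrate charged of the flask you put first, at 2.0 d
3. the amount of target, in percent of the substrate charged of the flask you put last, at 2.0 d

What does the west run show? Between 8.00 h and 50.0 h its target climbs almost straight while its substrate falls from 95.4% to 57.5%, and a rate proportional to substrate, all else steady, should have sagged with it.

What number do you take from that? The straight stretch of the west run reads 0.389 mM h⁻¹ of target, a reading that carries the scatter of its two ends. I call this slope, target per litre of the first phase per hour, the supply rate, on the guess that reagent crossing from the second phase is the rate-limiting step there.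

Does the south run test it? No. South averages 0.0150 mM h⁻¹, far below that rate, so it gives no test of that slope.

And if west was not at its limit? Then the supply rate reads what crossed in the west run, which is less than what can cross, and these readings do not tell me which case holds. Held to that rate, a flask charged with 0.059 M of substrate makes 31.6% in 2.0 d. That is my own figure for dusk, the flask at 70 °C like the west run, though dusk is charged with more substrate. Summer can pass that figure to the extent that more crosses than the slope shows.

The forecast gives summer > midnight > dusk > winter > spring > noon, with 97% first and 3% last, and it names its own risk: “the straight West line means transfer limitation”. I take its order, but its top asks for a mean rate of 1.19 mM h⁻¹, which is 3.06 times the supply rate, and the west run reads no such crossing.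

The simulation gives summer > midnight > dusk > winter > spring > noon, with 64.7% in summer and 3.16% in noon.

    reagent in the reaction phase ⇌ reagent in the second phase, rate k1*([reagent in the reaction phase] - [reagent in the second phase]/K1) per volume of the first phase (partition coefficient = 2.90, kL = 0.0560 h⁻¹)
    substrate + reagent in the reaction phase → target (k = 1.70 M⁻¹ h⁻¹, Ea = 73.0 kJ mol⁻¹)
    reagent in the reaction phase + target ⇌ idle adduct, settled at all times (K = 45.0 M⁻¹, ΔH = 7.00 kJ mol⁻¹)
    2 reagent in the reaction phase → homo dimer (k = 0.130 M⁻¹ h⁻¹, Ea = 67.0 kJ mol⁻¹)
    crystals ⇌ target, rate k5*(cs5 - [target]) while solid is left; crystals form when [target] > cs5 (solubility = 40.0 mM, k = 1.70 h⁻¹)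
    (constants at 70 °C)

Summer stands 32 percentage points under the forecast, with 64.6% of the reagent's own charge still in the second phase at 2.00 d. Its mean rate is 0.795 mM h⁻¹, twice the supply rate, so that slope was no ceiling for summer. Dusk, at the temperature of the west run, was reckoned at 31.6% from the slope and holds 35.5% of target at 2.00 d.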